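**Plan**
- Retrosynthesis: ring C, the 3-methylcyclohex-2-ene (C1 on C8 of the chromanone, C2=C3–CH3, C4H2, C5 with the 2,4-dihydroxyphenyl group, C6 with the aroyl group), is a retro-[4+2] pattern. Cutting C4–C5 and C6–C1 gives an E-chalcone (Cα=Cβ) and an 8-[(E)-3-methylbuta-1,3-dienyl]chromanone. The ortho-OH/C=O pair of the aroyl ring is the chelation site through which a chiral borate activates and steers the dienophile.
- Diene half: cut C8–vinyl (Stille coupling, then dehydration) and C2–aryl of the chromanone (asymmetric conjugate arylation of a chromone).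
- Dienophile half: cut Cα=Cβ (Claisen–Schmidt) and the aryl–prenyl bond (C-prenylation).
- Forward order: chalcone triacetate 9 (steps 1–6); chromone to (2S)-chromanone 21 (steps 7–13); diene 25 (steps 14–16); ring C closed in step 17; global deacetylation (step 18).
- Stereochemistry: C2 of the chromanone from Rh/chiral-diene catalysis. In ring C, trans C5/C6 comes from the E-enone, cis C6/C1 from the endo transition state, and the absolute sense from the VANOL borate.

Key step: step 17

Assumption: the absolute sense of induction in step 11 is assigned by analogy ((S,S)-diene ligand gives 2S as in cyclohexenone arylation); if it runs the opposite way, the mirror-image ligand is used and nothing else changes. Step 17 is written for the VANOL enantiomer whose borate exposes the αSi,βSi face of the enone.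

**Route**

Step 1
Reactants: 1 2,4-dihydroxyacetophenone; 2 prenyl bromide
Product: 3 1-[2,4-dihydroxy-3-(3-methylbut-2-enyl)phenyl]ethanone
Conditions: KOH (10% aq.), 0 °C → rt; chromatography
Reagents that add atoms: none
Why: Phenoxide C-allylation in water, where hydrogen bonding to oxygen disfavours O-alkylation and C3 between the two oxygens is the most nucleophilic carbon, so the 3-prenyl isomer should be separable from the O-prenyl and C5 isomers.

Step 2
Reactants: 3 1-[2,4-dihydroxy-3-(3-methylbut-2-enyl)phenyl]ethanone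
Product: 4 1-[2-hydroxy-4-(methoxymethoxy)-3-(3-methylbut-2-enyl)phenyl]ethanone
Conditions: MOMCl (1.1 equiv), K2CO3, acetone, 0 °C → rt
Reagents that add atoms: chloromethyl methyl ether, COCCl
Why: Williamson-type etherification of the free 4-OH only, because the 2-OH is held in a hydrogen bond to the acetyl group and stays free for the later boron chelation.

Step 3
Reactants: 5 2,4-dihydroxybenzaldehyde
Product: 6 2,4-bis(methoxymethoxy)benzaldehyde
Conditions: MOMCl (3 equiv), K2CO3 (excess), acetone, 0 °C → 50 °C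
Reagents that add atoms: chloromethyl methyl ether, COCCl
Why: Williamson-type etherification of both phenols under forcing conditions gives the base-stable aldehyde partner for the aldol condensation.

Step 4
Reactants: 4 1-[2-hydroxy-4-(methoxymethoxy)-3-(3-methylbut-2-enyl)phenyl]ethanone; 6 2,4-bis(methoxymethoxy)benzaldehyde
Product: 7 (E)-3-[2,4-bis(methoxymethoxy)phenyl]-1-[2-hydroxy-4-(methoxymethoxy)-3-(3-methylbut-2-enyl)phenyl]prop-2-en-1-one
Conditions: KOH, EtOH/H2O, rt
Reagents that add atoms: none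
Why: Claisen–Schmidt condensation with E1cB dehydration should give the E-enone only, and the MOM and prenyl groups are inert to hydroxide.

Step 5
Reactants: 7 tris-MOM chalcone
Product: 8 (E)-1-[2,4-dihydroxy-3-(3-methylbut-2-enyl)phenyl]-3-(2,4-dihydroxyphenyl)prop-2-en-1-one (morachalcone A)
Conditions: HCl (1.25 M in MeOH), rt
Reagents that add atoms: none
Why: Acid-catalysed acetal methanolysis removes the three MOM groups at room temperature, mild enough to spare the prenyl group and the E-enone.

Step 6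
Reactants: 8 morachalcone A
Product: 9 (E)-1-[4-acetoxy-2-hydroxy-3-(3-methylbut-2-enyl)phenyl]-3-(2,4-diacetoxyphenyl)prop-2-en-1-one
Conditions: Ac2O (3.2 equiv), pyridine, CH2Cl2, 0 °C
Reagents that add atoms: acetic anhydride, CC(=O)OC(C)=O
Why: Phenol acetylation with a limited amount of anhydride spares the chelated, poorly nucleophilic 2'-OH, and the three acetates lower the enone LUMO for step 17.

Step 7
Reactants: 10 7-hydroxy-4H-chromen-4-one
Product: 11 7-hydroxy-8-iodo-4H-chromen-4-one
Conditions: NIS (1.05 equiv), DMF, 0 °C → rt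
Reagents that add atoms: N-iodosuccinimide, O=C1CCC(=O)N1I
Why: Electrophilic aromatic iodination ortho to the 7-OH should go to C8, which is flanked by O7 and the ring oxygen and is the most electron-rich carbon, while the pyranone ring is deactivated.

Step 8
Reactants: 11 7-hydroxy-8-iodo-4H-chromen-4-one
Product: 12 8-iodo-7-(methoxymethoxy)-4H-chromen-4-one
Conditions: MOMCl, K2CO3, acetone, 0 °C → rt
Reagents that add atoms: chloromethyl methyl ether, COCCl
Why: Williamson-type etherification masks the phenol so that no phenoxide deactivates the chromone as a Michael acceptor in step 11.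

Step 9
Reactants: 13 4-bromobenzene-1,3-diol
Product: 14 1-bromo-2,4-bis(methoxymethoxy)benzene
Conditions: MOMCl (2.5 equiv), K2CO3, acetone, 0 °C → rt
Reagents that add atoms: chloromethyl methyl ether, COCCl
Why: Williamson-type etherification of both phenols gives a bromide that tolerates bromine–lithium exchange.

Step 10
Reactants: 14 1-bromo-2,4-bis(methoxymethoxy)benzene
Product: 17 [2,4-bis(methoxymethoxy)phenyl]boronic acid, via aryllithium 15 (not isolated), via lithium aryltriisopropoxyborate 16 (not isolated)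
Conditions: n-BuLi, THF, −78 °C; B(OiPr)3, −78 °C → rt; 1 M HCl to pH 5, 0 °C
Reagents that add atoms: triisopropyl borate, CC(C)OB(OC(C)C)OC(C)C; water, O
Why: Bromine–lithium exchange followed by borylation with a trialkyl borate is standard, and the brief cold work-up at pH 5 keeps the MOM ethers.

Step 11
Reactants: 12 8-iodo-7-(methoxymethoxy)-4H-chromen-4-one; 17 [2,4-bis(methoxymethoxy)phenyl]boronic acid
Product: 18 (2S)-2-[2,4-bis(methoxymethoxy)phenyl]-8-iodo-7-(methoxymethoxy)chroman-4-one
Conditions: [RhCl(C2H4)2]2 (2.5 mol%), (1S,4S)-2,5-diphenylbicyclo[2.2.2]octa-2,5-diene (5.5 mol%), K3PO4 (0.5 equiv), dioxane/H2O (10:1), 35 °C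
Reagents that add atoms: none
Why: In this Hayashi–Miyaura 1,4-addition the aryl–rhodium species held by the chiral diene inserts the C2=C3 bond of the chromone on one face and so sets C2 as S, while monovalent rhodium at 35 °C should leave the aryl iodide alone and the fully protected product has no phenoxide that could open the ring.

Step 12
Reactants: 18 (2S)-tris-MOM iodochromanone
Product: 20 (2S)-2-(2,4-dihydroxyphenyl)-7-hydroxy-8-iodochroman-4-one, via tris(trimethylsilyl) ether 19 (not isolated)
Conditions: TMSOTf (6 equiv), 2,2'-bipyridyl (9 equiv), MeCN, 0 °C → rt; then H2O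
Reagents that add atoms: trimethylsilyl trifluoromethanesulfonate, C[Si](C)(C)OS(=O)(=O)C(F)(F)F (its silyl groups stand in intermediate 19 only)
Why: Cleavage of aryl MOM ethers by a silyl triflate and 2,2'-bipyridyl runs through the aryl silyl ethers without a Brønsted acid, which should avoid ionising the electron-rich benzylic C2–O1 bond and so keep C2 intact.

Step 13
Reactants: 20 (2S)-2-(2,4-dihydroxyphenyl)-7-hydroxy-8-iodochroman-4-one
Product: 21 (2S)-7-acetoxy-2-(2,4-diacetoxyphenyl)-8-iodochroman-4-one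
Conditions: Ac2O (4 equiv), pyridine, CH2Cl2, 0 °C → rt
Reagents that add atoms: acetic anhydride, CC(=O)OC(C)=O
Why: Phenol acetylation gives the same protecting groups as in 9 and takes away the ring B phenols that could open the chromanone through a quinone methide.

Step 14
Reactants: 22 2-methylbut-3-yn-2-ol
Product: 23 (E)-2-methyl-4-(tributylstannyl)but-3-en-2-ol
Conditions: Bu3SnH, PdCl2(PPh3)2 (1 mol%), THF, 0 °C → rt
Reagents that add atoms: tributyltin hydride, CCCC[SnH](CCCC)CCCC
Why: Pd-catalysed syn-hydrostannation of a terminal alkyne, in which the bulky tertiary carbinol steers tin to the terminal carbon and so should give the E-vinylstannane.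

Step 15
Reactants: 21 (2S)-7-acetoxy-2-(2,4-diacetoxyphenyl)-8-iodochroman-4-one; 23 (E)-2-methyl-4-(tributylstannyl)but-3-en-2-ol
Product: 24 (2S)-7-acetoxy-2-(2,4-diacetoxyphenyl)-8-[(E)-3-hydroxy-3-methylbut-1-enyl]chroman-4-one
Conditions: Pd2(dba)3 (5 mol%), AsPh3 (20 mol%), CuI (10 mol%), DMF, 45 °C
Reagents that add atoms: none
Why: Stille coupling runs under neutral conditions with retention of alkene geometry, AsPh3 and CuI speed up transmetalation at the doubly ortho-substituted iodide, and the acetates and C2 are not touched.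

Step 16
Reactants: 24 (2S)-7-acetoxy-2-(2,4-diacetoxyphenyl)-8-[(E)-3-hydroxy-3-methylbut-1-enyl]chroman-4-one
Product: 25 (2S)-7-acetoxy-2-(2,4-diacetoxyphenyl)-8-[(E)-3-methylbuta-1,3-dienyl]chroman-4-one
Conditions: Burgess reagent (1.5 equiv), THF, rt → 50 °C
Reagents that add atoms: none
Why: Burgess dehydration of the tertiary allylic alcohol by syn-elimination toward a methyl group is neutral and should give the conjugated E-diene without touching the acetates or C2.

Step 17
Reactants: 9 chalcone triacetate (1.5 equiv); 25 (2S)-dienyl chromanone triacetate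
Product: 26 (2S)-7-acetoxy-8-[(1S,5S,6R)-6-[4-acetoxy-2-hydroxy-3-(3-methylbut-2-enyl)benzoyl]-5-(2,4-diacetoxyphenyl)-3-methylcyclohex-2-en-1-yl]-2-(2,4-diacetoxyphenyl)chroman-4-one
Conditions: B(OPh)3 (0.5 equiv), VANOL (0.5 equiv, enantiomer chosen for the 1S,5S,6R configuration of ring C), 4 Å MS, PhCF3, rt; then 25, rt → 40 °C; chromatography
Reagents that add atoms: none
Why: The borate from B(OPh)3 and VANOL takes up the 2'-phenol and the ketone oxygen of 9 as a six-membered chelate, which lowers the enone LUMO, and the diene of 25 then adds across Cα=Cβ in a concerted, asynchronous Diels–Alder reaction; the closest known reaction type is the chiral-borate-promoted enantioselective [4+2] cycloaddition of 2'-hydroxychalcones with 1-aryl-3-methylbuta-1,3-dienes. The one ring that closes, ring C, arises by intermolecular [4+2] annulation, suprafacial on both partners (four diene carbons plus Cα and Cβ). The trans relation at C5/C6 is carried over stereospecifically from the E-enone, the cis relation at C6/C1 comes from the endo transition state in which the boron-bound aroyl unit lies under the diene, and the absolute configuration (1S,5S,6R) comes from the chosen ligand enantiomer, which should block the αRe,βRe face so that the diene bonds to the αSi,βSi face. C2 of the chromanone is a spectator. The regioselectivity (CH2 terminus to Cβ, aryl-bearing terminus to Cα) is secured by the match of the largest HOMO coefficient at the unsubstituted diene terminus with the largest LUMO coefficient at Cβ, and the site selectivity by the fact that only 9 has an ortho-hydroxy ketone that can chelate boron while the prenyl group and the chromanone ketone are no dienophiles. Endo over exo and the facial selectivity are the demanding ones, and because 25 is a single enantiomer every stereoisomeric by-product is a diastereomer of 26 and should be removable by chromatography.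

Step 18
Reactants: 26 cycloadduct hexaacetate
Product: 27 (2S)-2-(2,4-dihydroxyphenyl)-8-[(1S,5S,6R)-6-[2,4-dihydroxy-3-(3-methylbut-2-enyl)benzoyl]-5-(2,4-dihydroxyphenyl)-3-methylcyclohex-2-en-1-yl]-7-hydroxychroman-4-one (target)
Conditions: NH4OAc (12 equiv), MeOH/H2O (4:1), rt → 35 °C, argon
Reagents that add atoms: none
Why: Hydrolysis of aryl acetates at near-neutral pH is chosen so that neither C2 of the chromanone (ring opening under base) nor the ketone α-carbon C6 (epimerisation) should be disturbed.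

**Compound list**

1 | 2,4-dihydroxyacetophenone | CC(=O)c1ccc(O)cc1O | starting material
2 | prenyl bromide (1-bromo-3-methylbut-2-ene) | CC(C)=CCBr | starting material
3 | 1-[2,4-dihydroxy-3-(3-methylbut-2-enyl)phenyl]ethanone | CC(=O)c1ccc(O)c(CC=C(C)C)c1O | intermediate
4 | 1-[2-hydroxy-4-(methoxymethoxy)-3-(3-methylbut-2-enyl)phenyl]ethanone | CC(=O)c1ccc(OCOC)c(CC=C(C)C)c1O | intermediate
5 | 2,4-dihydroxybenzaldehyde | O=Cc1ccc(O)cc1O | starting material
6 | 2,4-bis(methoxymethoxy)benzaldehyde | COCOc1ccc(C=O)c(OCOC)c1 | intermediate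
7 | (E)-3-[2,4-bis(methoxymethoxy)phenyl]-1-[2-hydroxy-4-(methoxymethoxy)-3-(3-methylbut-2-enyl)phenyl]prop-2-en-1-one | CC(C)=CCc1c(OCOC)ccc(C(=O)/C=C/c2ccc(OCOC)cc2OCOC)c1O | intermediate
8 | morachalcone A, (E)-1-[2,4-dihydroxy-3-(3-methylbut-2-enyl)phenyl]-3-(2,4-dihydroxyphenyl)prop-2-en-1-one | CC(C)=CCc1c(O)ccc(C(=O)/C=C/c2ccc(O)cc2O)c1O | intermediate
9 | (E)-1-[4-acetoxy-2-hydroxy-3-(3-methylbut-2-enyl)phenyl]-3-(2,4-diacetoxyphenyl)prop-2-en-1-one | CC(C)=CCc1c(OC(C)=O)ccc(C(=O)/C=C/c2ccc(OC(C)=O)cc2OC(C)=O)c1O | intermediate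
10 | 7-hydroxy-4H-chromen-4-one | O=c1ccoc2cc(O)ccc12 | starting material
11 | 7-hydroxy-8-iodo-4H-chromen-4-one | O=c1ccoc2c(I)c(O)ccc12 | intermediate
12 | 8-iodo-7-(methoxymethoxy)-4H-chromen-4-one | COCOc1ccc2c(=O)ccoc2c1I | intermediate
13 | 4-bromobenzene-1,3-diol | Oc1ccc(Br)c(O)c1 | starting material
14 | 1-bromo-2,4-bis(methoxymethoxy)benzene | COCOc1ccc(Br)c(OCOC)c1 | intermediate
15 | [2,4-bis(methoxymethoxy)phenyl]lithium | [Li]c1ccc(OCOC)cc1OCOC | intermediate (not isolated)
16 | lithium [2,4-bis(methoxymethoxy)phenyl]tri(propan-2-yloxy)borate | [Li+].CC(C)O[B-](OC(C)C)(OC(C)C)c1ccc(OCOC)cc1OCOC | intermediate (not isolated)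
17 | [2,4-bis(methoxymethoxy)phenyl]boronic acid | COCOc1ccc(B(O)O)c(OCOC)c1 | intermediate
18 | (2S)-2-[2,4-bis(methoxymethoxy)phenyl]-8-iodo-7-(methoxymethoxy)chroman-4-one | COCOc1ccc2c(c1I)O[C@H](c1ccc(OCOC)cc1OCOC)CC2=O | intermediate
19 | (2S)-2-[2,4-bis(trimethylsilyloxy)phenyl]-8-iodo-7-(trimethylsilyloxy)chroman-4-one | C[Si](C)(C)Oc1ccc2c(c1I)O[C@H](c1ccc(O[Si](C)(C)C)cc1O[Si](C)(C)C)CC2=O | intermediate (not isolated)
20 | (2S)-2-(2,4-dihydroxyphenyl)-7-hydroxy-8-iodochroman-4-one | Oc1ccc2c(c1I)O[C@H](c1ccc(O)cc1O)CC2=O | intermediate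
21 | (2S)-7-acetoxy-2-(2,4-diacetoxyphenyl)-8-iodochroman-4-one | CC(=O)Oc1ccc2c(c1I)O[C@H](c1ccc(OC(C)=O)cc1OC(C)=O)CC2=O | intermediate
22 | 2-methylbut-3-yn-2-ol | CC(C)(O)C#C | starting material
23 | (E)-2-methyl-4-(tributylstannyl)but-3-en-2-ol | CCCC[Sn](CCCC)(CCCC)/C=C/C(C)(C)O | intermediate
24 | (2S)-7-acetoxy-2-(2,4-diacetoxyphenyl)-8-[(E)-3-hydroxy-3-methylbut-1-enyl]chroman-4-one | CC(=O)Oc1ccc2c(c1/C=C/C(C)(C)O)O[C@H](c1ccc(OC(C)=O)cc1OC(C)=O)CC2=O | intermediate
25 | (2S)-7-acetoxy-2-(2,4-diacetoxyphenyl)-8-[(E)-3-methylbuta-1,3-dienyl]chroman-4-one | CC(=O)Oc1ccc2c(c1/C=C/C(C)=C)O[C@H](c1ccc(OC(C)=O)cc1OC(C)=O)CC2=O | intermediate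
26 | (2S)-7-acetoxy-8-[(1S,5S,6R)-6-[4-acetoxy-2-hydroxy-3-(3-methylbut-2-enyl)benzoyl]-5-(2,4-diacetoxyphenyl)-3-methylcyclohex-2-en-1-yl]-2-(2,4-diacetoxyphenyl)chroman-4-one | CC(C)=CCc1c(OC(C)=O)ccc(C(=O)[C@H]2[C@@H](c3c(OC(C)=O)ccc4c3O[C@H](c3ccc(OC(C)=O)cc3OC(C)=O)CC4=O)C=C(C)C[C@@H]2c2ccc(OC(C)=O)cc2OC(C)=O)c1O | intermediate
27 | (2S)-2-(2,4-dihydroxyphenyl)-8-[(1S,5S,6R)-6-[2,4-dihydroxy-3-(3-methylbut-2-enyl)benzoyl]-5-(2,4-dihydroxyphenyl)-3-methylcyclohex-2-en-1-yl]-7-hydroxychroman-4-one | CC(C)=CCc1c(O)ccc(C(=O)[C@H]2[C@@H](c3c(O)ccc4c3O[C@H](c3ccc(O)cc3O)CC4=O)C=C(C)C[C@@H]2c2ccc(O)cc2O)c1O | target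

**Count**
Total steps: 18. Longest linear sequence: 9 steps (steps 7, 8, 11, 12, 13, 15, 16, 17, 18, from 10).

**Steps most likely to fail**

1. Step 17. The cycloaddition may stall through product inhibition of the borate, or may proceed with poor endo/exo or facial control. Fallback: the same two partners 9 and 25 are combined under electron-transfer catalysis by zerovalent silver nanoparticles on SiO2 (prepared from AgBF4 and Bu4NBH4) in CH2Cl2 at 50 °C. This needs no chelating chiral ligand and turns over without boron. The endo isomers, which are diastereomers because C2 is fixed, would be separated by preparative HPLC to give 26, where the route is rejoined. No new compound arises (F0).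

2. Step 11. The ortho-substituted boronic acid may transmetalate slowly or protodeboronate, the aryl iodide may be attacked, or face selectivity at C2 may be low. Fallback by chalcone cyclisation and kinetic resolution, setting out from 1 and 6 and returning at 18. Compound 1 is iodinated (I2, HIO3, aq. EtOH) to 1-(2,4-dihydroxy-3-iodophenyl)ethanone F1, and its free 4-OH is protected (MOMCl, K2CO3, acetone) to give 1-[2-hydroxy-3-iodo-4-(methoxymethoxy)phenyl]ethanone F2. Claisen–Schmidt condensation with 6 (KOH, EtOH) gives (E)-3-[2,4-bis(methoxymethoxy)phenyl]-1-[2-hydroxy-3-iodo-4-(methoxymethoxy)phenyl]prop-2-en-1-one F3. Oxa-Michael ring closure (NaOAc, EtOH, reflux) gives racemic 2-[2,4-bis(methoxymethoxy)phenyl]-8-iodo-7-(methoxymethoxy)chroman-4-one F4. Asymmetric transfer hydrogenation with RuCl(p-cymene)[(R,R)-TsDPEN] in HCO2H/Et3N should reduce the 2R enantiomer to (2R,4R)-2-[2,4-bis(methoxymethoxy)phenyl]-8-iodo-7-(methoxymethoxy)chroman-4-ol F5 and leave (2S)-18, which is separated and carried on.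

3. Step 18. Cleavage of the hindered acetates may be slow, and forcing it with base may open the chromanone ring and scramble C2. Fallback by a change of protecting groups on the chromanone half, setting out from 20 (with 23 and 9) and returning at 27. Triol 20 is silylated (TBSCl, imidazole, DMF) to (2S)-2-[2,4-bis(tert-butyldimethylsilyloxy)phenyl]-7-(tert-butyldimethylsilyloxy)-8-iodochroman-4-one F6. Stille coupling with 23 as in step 15 gives the (E)-3-hydroxy-3-methylbut-1-enyl compound F7, and Burgess dehydration gives the (E)-3-methylbuta-1,3-dienyl compound F8. Cycloaddition with 9 as in step 17 gives the mixed triacetate tris-silyl ether adduct F9. Its three acetates are removed first (K2CO3, MeOH, 0 °C, short time) while ring B stays silylated and cannot form a quinone methide, giving the tris-silyl ether F10. Desilylation with Et3N·3HF in THF/MeCN then gives 27.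

**Further compounds**

F0 | step 17 | none | none
F1 | step 11 | 1-(2,4-dihydroxy-3-iodophenyl)ethanone | CC(=O)c1ccc(O)c(I)c1O
F2 | step 11 | 1-[2-hydroxy-3-iodo-4-(methoxymethoxy)phenyl]ethanone | CC(=O)c1ccc(OCOC)c(I)c1O
F3 | step 11 | (E)-3-[2,4-bis(methoxymethoxy)phenyl]-1-[2-hydroxy-3-iodo-4-(methoxymethoxy)phenyl]prop-2-en-1-one | COCOc1ccc(/C=C/C(=O)c2ccc(OCOC)c(I)c2O)c(OCOC)c1
F4 | step 11 | racemic 2-[2,4-bis(methoxymethoxy)phenyl]-8-iodo-7-(methoxymethoxy)chroman-4-one | COCOc1ccc2c(c1I)OC(c1ccc(OCOC)cc1OCOC)CC2=O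
F5 | step 11 | (2R,4R)-2-[2,4-bis(methoxymethoxy)phenyl]-8-iodo-7-(methoxymethoxy)chroman-4-ol | COCOc1ccc2c(c1I)O[C@@H](c1ccc(OCOC)cc1OCOC)C[C@H]2O
F6 | step 18 | (2S)-2-[2,4-bis(tert-butyldimethylsilyloxy)phenyl]-7-(tert-butyldimethylsilyloxy)-8-iodochroman-4-one | CC(C)(C)[Si](C)(C)Oc1ccc2c(c1I)O[C@H](c1ccc(O[Si](C)(C)C(C)(C)C)cc1O[Si](C)(C)C(C)(C)C)CC2=O
F7 | step 18 | (2S)-2-[2,4-bis(tert-butyldimethylsilyloxy)phenyl]-7-(tert-butyldimethylsilyloxy)-8-[(E)-3-hydroxy-3-methylbut-1-enyl]chroman-4-one | CC(C)(C)[Si](C)(C)Oc1ccc2c(c1/C=C/C(C)(C)O)O[C@H](c1ccc(O[Si](C)(C)C(C)(C)C)cc1O[Si](C)(C)C(C)(C)C)CC2=O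
F8 | step 18 | (2S)-2-[2,4-bis(tert-butyldimethylsilyloxy)phenyl]-7-(tert-butyldimethylsilyloxy)-8-[(E)-3-methylbuta-1,3-dienyl]chroman-4-one | CC(C)(C)[Si](C)(C)Oc1ccc2c(c1/C=C/C(C)=C)O[C@H](c1ccc(O[Si](C)(C)C(C)(C)C)cc1O[Si](C)(C)C(C)(C)C)CC2=O
F9 | step 18 | (2S)-8-[(1S,5S,6R)-6-[4-acetoxy-2-hydroxy-3-(3-methylbut-2-enyl)benzoyl]-5-(2,4-diacetoxyphenyl)-3-methylcyclohex-2-en-1-yl]-2-[2,4-bis(tert-butyldimethylsilyloxy)phenyl]-7-(tert-butyldimethylsilyloxy)chroman-4-one | CC(C)=CCc1c(OC(C)=O)ccc(C(=O)[C@H]2[C@@H](c3c(O[Si](C)(C)C(C)(C)C)ccc4c3O[C@H](c3ccc(O[Si](C)(C)C(C)(C)C)cc3O[Si](C)(C)C(C)(C)C)CC4=O)C=C(C)C[C@@H]2c2ccc(OC(C)=O)cc2OC(C)=O)c1O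
F10 | step 18 | (2S)-2-[2,4-bis(tert-butyldimethylsilyloxy)phenyl]-7-(tert-butyldimethylsilyloxy)-8-[(1S,5S,6R)-6-[2,4-dihydroxy-3-(3-methylbut-2-enyl)benzoyl]-5-(2,4-dihydroxyphenyl)-3-methylcyclohex-2-en-1-yl]chroman-4-one | CC(C)=CCc1c(O)ccc(C(=O)[C@H]2[C@@H](c3c(O[Si](C)(C)C(C)(C)C)ccc4c3O[C@H](c3ccc(O[Si](C)(C)C(C)(C)C)cc3O[Si](C)(C)C(C)(C)C)CC4=O)C=C(C)C[C@@H]2c2ccc(O)cc2O)c1O
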